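The constants were chosen freely; the result is computed.

The easy count comes first: each capped end uses up one one-sided end group, so c(capped ends) cannot pass 0.0480 M.

    first end groups + second end groups ⇌ links (K1 = 1.56 M⁻¹, k1 = 0.0258 M⁻¹ s⁻¹)
    first end groups + one-sided end groups → capped ends (k2 = 0.639 M⁻¹ s⁻¹)
    second end groups ⇌ dormant form (K3 = 1.21, k3 = 0.0101 s⁻¹)
    2 second end groups → self-condensation product (k4 = 0.00262 M⁻¹ s⁻¹)

common to all: one-sided end groups 0.0480 M

| flask | first end groups | second end groups | remark | time |
|---|---|---|---|---|
| dawn | 0.48 M | 0.480 M | one stirred flow tank at steady state, fed with the mixture as stated, mean residence time 1.5 min |  |
| autumn | 0.48 M (fed, over 1.50 min) | 0.480 M | all but first end groups at the start; first end groups goes in evenly over 1.50 min, the run ends at 1.5 min | 1.5 min |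
| noon | 0.48 M | 0.480 M | everything together in a closed stirred flask, run for 1.5 min | 1.5 min |
| spring | 0.48 M | 0.480 M (fed, over 1.50 min) | all but second end groups at the start; second end groups goes in evenly over 1.50 min, the run ends at 1.5 min | 1.5 min |

- a doubled species enters its step squared and goes two at a time
- the stated concentrations are those of everything mixed, before any reaction; amounts are the same in each set-up
- the feed brings no volume worth counting
- run time (autumn): 1.5 min

- the set-up with the highest share of links in all that became links or capped ends, at the outlet or at the end ("none" if the first two lie within 2 percentage points) (dawn / autumn / noon / spring / none)
- share of links in all that became links or capped ends, at the outlet or at the end, dawn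
- share of links in all that became links or capped ends, at the outlet or at the end, autumn
- share of links in all that became links or capped ends, at the outlet or at the end, noon
- share of links in all that became links or capped ends, at the outlet or at the end, spring

**Fastest rung.** In noon, first end groups stand at ten times the one-sided end groups, so capping is pseudo-first-order in one-sided end groups, with c(first end groups) setting its pace. The half-life of one-sided end groups at that concentration is 0.0377 min, which is far shorter than the run of 1.5 min. Capped ends should therefore reach 10.0% of the first end groups charged almost at once.

**Middle rungs.** Second end groups and dormant form relax, both ways together, with a half-life of 0.626 min. Linking has a forward half-life of 0.933 min at the charged c(second end groups). Both are shorter than the run, but the run spans just 1.61 of these linking half-lives, and the feeds of autumn and spring last until its end, so balance serves here as a reference and not as the expected state at the end of the run.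

**Slowest rung.** Self-condensation has a first half-life of 6.63 min, longer than the run, so this reckoning leaves it out.

**Balance share.** At balance, dormant form is 1.21 times the free second end groups, and c(links) is 1.56 M⁻¹ times c(first end groups) times c(second end groups). With capped ends at 0.0480 M, this gives c(links) = 0.0927 M. The balance share, c(links) over c(links) plus c(capped ends), is then 65.9%. This figure contains no time, so it gives one value for every set-up and no ranking.

**The forecast.** It ranks noon first, with dawn 63.8%, autumn 56%, noon 67% and spring 63%, on the ground that “having both end groups concentrated from the start (noon) does this best”. Unlike the balance share, it separates the set-ups.

**The result.** The simulation also puts noon first, with dawn 63.8%, autumn 56.7%, noon 67.6% and spring 63.8%. Noon's lead of 3.8 percentage points would have to fall below 2 points for the answer to become "none". Noon reads above the balance share, and autumn below it. Autumn read at 4.0 min holds 0.0326 M of self-condensation product, which leaves 0.415 M of second end groups, counting free, dormant and linked together. The same balance then gives 0.0821 M of links and a share of 63.1%. That flask reads 63.0%, with links at 17.0% of the first end groups charged.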